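(The earlier runs and the new flask are simulated from invented constants; scatter was added.)

A single exponential cannot pass through all of Sunday's readings: the one through the first reading runs 1.7 percentage points above the last, against a scatter of 0.5 points.

| flask | starting material | gas phase | remark | time |
|---|---|---|---|---|
| Sunday's | 0.24 M | 22 mM (held) | run made earlier |  |
| flask | 0.12 M | 22 mM (held) |  | 4.0 min |

- Sunday's (time / s: target / %, crystals / %): 10.0: 13.3, 2.0; 20.0: 24.5, 12.9; 30.0: 35.5, 24.1; 50.0: 49.3, 39.4

(readings scatter by 0.5 percentage points)

- what is said of target includes crystals
- crystals is a solid; its amount is given per volume of the solution
- at the start none of the gas phase is in solution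

1. target and crystals together at 4.0 min, in percent of the starting material charged
2. concentration of dissolved gas in solution at 4.0 min, in percent of saturation

We build the flask one process at a time. Take the main step by itself: with the gas held, starting material decays as a pseudo-first-order step. The first reading gives 0.0143 /s, which is one power of ten of starting material every 161 s. The flask's 4.0 min is 1.49 powers of ten, so 3.25 % stays and 96.7 % is made.

Now add the crystals. Target minus crystals, the dissolved target, reads 27.1 mM at the first reading and 23.8 mM at the last. Crystals are counted in target, so the passage into them is by itself no loss from the total, and we carry the dissolved target on to the next step.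

Then add the rest. We read Sunday's gap as a further step that eats dissolved target, and spread it from the first reading to the last. That gives the drain, the concentration lost from the total per unit time, of 0.103 mM/s. We assume it follows the dissolved target and the gas, which the flask shares with Sunday's run, and not the charge. Over 4.0 min it takes 24.6 mM, which is 21 points of the flask's charge. So we commit to about 76.2 %, as a rough figure.

The forecast gives 95 % and 99 %, on the ground that “the total is about first order in starting material”.

The flask gives 55.2 %, with dissolved gas at 99.3 %.

    gas phase ⇌ dissolved gas, rate k1*(csat - [dissolved gas]) (kL = 1.25 /s)
    starting material + dissolved gas → target (k = 0.867 /M/s)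
    dissolved gas + target → over-reacted product (k = 0.371 /M/s)
    starting material ⇌ dormant form (K = 1.80, k = 0.00324 /s)
    crystals ⇌ target, rate k5*(cs5 - [target]) while solid is left; crystals form when [target] > cs5 (solubility = 20.0 mM, k = 0.334 /s)

At 4.00 min the flask's over-reacted product holds 32.1 % of the charge, which is 38.5 mM where our drain reckoned 24.6 mM. Carried to the neighbour charged with 0.072 M, the same 24.6 mM is 34.2 % of its charge, and there over-reacted product stands at 51.6 %, which is 37.2 mM.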